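## Retrosynthetic overview

- Numbering (drimane-type): ring A = C1–C5 + C10, ring B = C5–C10; C11 = ArCH2 on C9, C12 = exocyclic CH2 on C8, C19 = carboxyl carbon on C4.
- Disconnections: (a) hydroxynaphthoquinone from an aryl bromide and an alkoxycyclobutenedione by ring expansion (last ring); (b) ring A by the C3–C4 bond, through conjugate reduction/enolate alkylation of an α-substituted acrylate, which also creates quaternary C4; (c) ring B by an intermolecular [4+2] that forms C5–C6 and C9–C10 from a (Z)-2-silyloxy diene (C6=C7–C8(OSi)=C9–C11–aryl) and an (E)-β,β-disubstituted β,γ-unsaturated α-keto ester (C19–C4(=O)–C5=C10(CH3)–C1–C2–C3–Cl), two fragments of similar size joined at quaternary C10.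
- Enabling feature: in ring B the sp2 carbon C8 (the methylidene carbon, read as a ketone) stands 1,4 to C5, and C5 carries C4 with the carboxyl carbon C19 (read as a 1,2-dicarbonyl). Donor at C8 and acceptor at C4 polarise diene and dienophile so that C9 bonds to the fully substituted C10, and both C=O groups later become C=CH2 in one operation.
- Ring order: ring B (step 8), ring A (step 10), quinone ring (step 13).

Key step: step 8

Remark: 2-bromo-6-methylbenzaldehyde, 5-chloropent-1-yne and di-tert-butyl squarate are taken as commercial; the facial sense of the copper catalyst on this substrate class is an assumption, so the (R,R) ligand [t-Bu-box = 2,2′-(propane-2,2-diyl)bis((4R)-4-tert-butyl-4,5-dihydrooxazole)] is written and its antipode would be used if the opposite face is delivered.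

## Route

Step 1
Reactants: 1 2-bromo-6-methylbenzaldehyde
Product: 2 (2-bromo-6-methylphenyl)methanol
Conditions: NaBH4, MeOH, 0 °C
Reagents that add atoms: none
Why: Borohydride reduction of the aldehyde is chemoselective and leaves the aryl bromide untouched.

Step 2
Reactants: 2 (2-bromo-6-methylphenyl)methanol
Product: 3 1-bromo-2-(bromomethyl)-3-methylbenzene
Conditions: PBr3, Et2O, 0 °C → rt
Reagents that add atoms: phosphorus tribromide, BrP(Br)Br
Why: The benzylic alcohol is brominated by SN2 displacement of its phosphite ester (PBr3 bromination).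

Step 3
Reactants: 3 1-bromo-2-(bromomethyl)-3-methylbenzene
Product: 4 3-(2-bromo-6-methylphenyl)-N-methoxy-N-methylpropanamide
Conditions: LiN(i-Pr)2, N-methoxy-N-methylacetamide, THF, −78 °C; then 3, −78 → −20 °C
Reagents that add atoms: N-methoxy-N-methylacetamide, CC(=O)N(C)OC
Why: Enolate alkylation of the lithium enolate of the Weinreb acetamide by the reactive benzylic bromide at low temperature installs C9 and C8.

Step 4
Reactants: 4 3-(2-bromo-6-methylphenyl)-N-methoxy-N-methylpropanamide
Product: 5 5-(2-bromo-6-methylphenyl)pent-1-en-3-one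
Conditions: CH2=CHMgBr, THF, −20 → 0 °C; inverse quench into cold 1 M HCl
Reagents that add atoms: vinylmagnesium bromide, C=C[Mg]Br
Why: In the Weinreb ketone synthesis the chelated tetrahedral adduct stops at the ketone, and the cold acidic quench keeps the liberated amine from adding to the vinyl ketone.

Step 5
Reactants: 5 5-(2-bromo-6-methylphenyl)pent-1-en-3-one
Product: 6 tert-butyl{[(3Z)-5-(2-bromo-6-methylphenyl)penta-1,3-dien-3-yl]oxy}dimethylsilane
Conditions: t-BuMe2SiOTf, Et3N, Et2O, 0 °C
Reagents that add atoms: tert-butyldimethylsilyl triflate, CC(C)(C)[Si](C)(C)OS(=O)(=O)C(F)(F)F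
Why: Soft enolisation/O-silylation toward the only α-CH2 (C9) should give the 2-silyloxy diene, and silyl triflate/amine conditions are expected to favour the (Z) enol ether, which holds C11 outside in the s-cis diene.

Step 6
Reactants: 7 5-chloropent-1-yne
Product: 9 (1E)-5-chloro-1-iodo-2-methylpent-1-ene, via alkenylalane 8 (not isolated)
Conditions: Me3Al, Cp2ZrCl2 (25 mol %), CH2Cl2, 0 °C → rt; then I2, THF, −30 → 0 °C
Reagents that add atoms: trimethylaluminium, C[Al](C)C; iodine, II
Why: Negishi carboalumination adds methyl and aluminium syn across the terminal alkyne and iodinolysis proceeds with retention, which fixes the methyl cis to the future C5 substituent.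

Step 7
Reactants: 9 (1E)-5-chloro-1-iodo-2-methylpent-1-ene
Product: 11 tert-butyl (3E)-7-chloro-4-methyl-2-oxohept-3-enoate, via alkenyllithium 10 (not isolated)
Conditions: t-BuLi (2 equiv), Et2O, −78 °C; cannulated into (t-BuO2C)2 (3 equiv), THF, −78 °C; AcOH quench
Reagents that add atoms: di-tert-butyl oxalate, CC(C)(C)OC(=O)C(=O)OC(C)(C)C
Why: Iodine–lithium exchange keeps the alkene geometry, and monoacylation by excess oxalate under inverse addition gives the α-keto ester because the tetrahedral adduct is stable at −78 °C; the alkyl chloride is inert at this temperature.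

Step 8
Reactants: 6 tert-butyl{[(3Z)-5-(2-bromo-6-methylphenyl)penta-1,3-dien-3-yl]oxy}dimethylsilane; 11 tert-butyl (3E)-7-chloro-4-methyl-2-oxohept-3-enoate
Product: 13 tert-butyl 2-[(1S,2S,3S)-3-[(2-bromo-6-methylphenyl)methyl]-2-(3-chloropropyl)-2-methyl-4-oxocyclohexyl]-2-oxoacetate, via silyl enol ether 12 (not isolated)
Conditions: [Cu((R,R)-t-Bu-box)](SbF6)2 (10 mol %), 4 Å MS, CH2Cl2, −40 → −10 °C; then HF·pyridine, THF, 0 °C
Reagents that add atoms: none
Why: Proposed new method: the cationic divalent copper bis(oxazoline) complex chelates the 1,2-dicarbonyl of 11 and lowers the LUMO of its (E)-β,β-disubstituted enone, so that the (Z)-2-silyloxy diene 6 adds in a concerted but strongly asynchronous normal-demand Diels–Alder reaction in which the enol-ether carbon C9 bonds to the β-carbon C10 ahead of C6–C5 (a stepwise Mukaiyama–Michael/ring-closing Michael course, or a hetero-cycloaddition followed by a [3,3] shift, would end in the same carbocycle). The closest known reaction types are Lewis-acid-promoted Diels–Alder reactions of 2-silyloxy dienes with β,β-disubstituted enones, which build a quaternary carbon next to a tertiary one, and copper bis(oxazoline)-catalysed enantioselective cycloadditions and conjugate additions of β-monosubstituted β,γ-unsaturated α-keto esters; catalytic enantiocontrol on a β,β-disubstituted keto ester in a carbo-Diels–Alder reaction is the new element. Ring B closes by a suprafacial six-membered [4+2] closure, both new bonds forming on one face of each π system. The C10/C5 relationship (C4 acyl cis to the C10 methyl) is copied from the (E) geometry of 11, C9 follows from endo approach of the chelated acyl group combined with the (Z) enol ether that holds C11 outside (C11 cis to C4 and to the C10 methyl), and the absolute configuration is set by the tert-butyl groups of the ligand, which shield one face of the square-planar chelate. The step needs regioselectivity (C9 to C10), endo selectivity and face selectivity: the first is secured by the 1,4 donor/acceptor pairing (silyloxy on C8, keto ester on C5), the second by the small methyl taking the endo position beside the acyl group, and the kinetic adduct carries all three large ring substituents equatorial, so single epimerisation at C5 is uphill. Buffered HF·pyridine then protonates C7 of the silyl enol ether and reveals the C8 ketone without touching C9.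

Step 9
Reactants: 13 tert-butyl 2-[(1S,2S,3S)-3-[(2-bromo-6-methylphenyl)methyl]-2-(3-chloropropyl)-2-methyl-4-oxocyclohexyl]-2-oxoacetate
Product: 14 tert-butyl 2-[(1S,2S,3R)-3-[(2-bromo-6-methylphenyl)methyl]-2-(3-chloropropyl)-2-methyl-4-methylidenecyclohexyl]prop-2-enoate
Conditions: Zn, CH2Br2, TiCl4, THF/CH2Cl2, 0 °C → rt (excess reagent)
Reagents that add atoms: dibromomethane, BrCBr
Why: Lombardo–Takai methylenation is non-basic, so both ketones (C8 and C4) should be converted to C=CH2 without epimerising C5 or C9, while the tert-butyl ester, the alkyl chloride and the aryl bromide are left alone.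

Step 10
Reactants: 14 tert-butyl 2-[(1S,2S,3R)-3-[(2-bromo-6-methylphenyl)methyl]-2-(3-chloropropyl)-2-methyl-4-methylidenecyclohexyl]prop-2-enoate
Product: 16 tert-butyl (1S,4aS,5R,8aS)-5-[(2-bromo-6-methylphenyl)methyl]-1,4a-dimethyl-6-methylidenedecahydronaphthalene-1-carboxylate, via lithium enolate 15 (not isolated)
Conditions: LiBH(s-Bu)3 (L-Selectride, 1.05 equiv), THF, −78 °C; then DMPU, −78 → 40 °C
Reagents that add atoms: none
Why: Conjugate hydride addition to the β-unsubstituted acrylate gives the tetrasubstituted ester enolate, which closes ring A by 6-exo-tet displacement of chloride (reductive enolate alkylation); allylic 1,3-strain holds the C5–H bond in the enolate plane, so C3 adds on the face flanked by C10 and the new methyl ends anti to H5 (axial, cis to the C10 methyl) with the ester equatorial.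

Step 11
Reactants: 17 3,4-di-tert-butoxycyclobut-3-ene-1,2-dione
Product: 19 3-tert-butoxy-4-methylcyclobut-3-ene-1,2-dione, via lithium alkoxide 18 (not isolated)
Conditions: MeLi, THF, −78 °C; then (CF3CO)2O, −78 → 0 °C; aq NH4Cl
Reagents that add atoms: methyllithium, [Li]C
Why: 1,2-Addition of methyllithium to the squarate followed by trifluoroacetylation of the carbinol triggers the known carbonyl transposition with loss of one tert-butoxy group.

Step 12
Reactants: 16 tert-butyl (1S,4aS,5R,8aS)-5-[(2-bromo-6-methylphenyl)methyl]-1,4a-dimethyl-6-methylidenedecahydronaphthalene-1-carboxylate; 19 3-tert-butoxy-4-methylcyclobut-3-ene-1,2-dione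
Product: 21 tert-butyl (1S,4aS,5R,8aS)-5-{[2-(2-tert-butoxy-1-hydroxy-3-methyl-4-oxocyclobut-2-en-1-yl)-6-methylphenyl]methyl}-1,4a-dimethyl-6-methylidenedecahydronaphthalene-1-carboxylate (either configuration at the carbinol carbon), via aryllithium 20 (not isolated)
Conditions: t-BuLi (2.1 equiv), THF, −78 °C; then 19, −78 °C; aq NH4Cl
Reagents that add atoms: none
Why: Bromine–lithium exchange is fast at −78 °C beside the hindered tert-butyl ester, and the aryllithium adds 1,2 to the more electrophilic carbonyl of 19, the one next to the alkoxy-bearing carbon and not the vinylogous ester carbonyl.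

Step 13
Reactants: 21 tert-butyl (1S,4aS,5R,8aS)-5-{[2-(2-tert-butoxy-1-hydroxy-3-methyl-4-oxocyclobut-2-en-1-yl)-6-methylphenyl]methyl}-1,4a-dimethyl-6-methylidenedecahydronaphthalene-1-carboxylate
Product: 23 tert-butyl (1S,4aS,5R,8aS)-5-[(7-tert-butoxy-2,6-dimethyl-5,8-dioxo-5,8-dihydronaphthalen-1-yl)methyl]-1,4a-dimethyl-6-methylidenedecahydronaphthalene-1-carboxylate, via hydroquinone 22 (not isolated)
Conditions: toluene (degassed), 110 °C; then Ag2O, MgSO4, Et2O, rt
Reagents that add atoms: none
Why: In the Moore rearrangement, 4π ring opening gives an aryl vinylketene that closes by 6π electrocyclisation onto the only free ortho position and tautomerises to the hydroquinone, which Ag2O oxidises to the quinone; this places the alkoxy-flanked carbonyl peri to C11 and the quinone methyl on the far side.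

Step 14
Reactants: 23 tert-butyl (1S,4aS,5R,8aS)-5-[(7-tert-butoxy-2,6-dimethyl-5,8-dioxo-5,8-dihydronaphthalen-1-yl)methyl]-1,4a-dimethyl-6-methylidenedecahydronaphthalene-1-carboxylate
Product: 25 (1S,4aS,5R,8aS)-5-[(7-hydroxy-2,6-dimethyl-5,8-dioxo-5,8-dihydronaphthalen-1-yl)methyl]-1,4a-dimethyl-6-methylidenedecahydronaphthalene-1-carboxylic acid, via bis(trimethylsilyl) derivative 24 (not isolated)
Conditions: Me3SiOTf, 2,6-lutidine, CH2Cl2, 0 °C → rt; then aq citric acid
Reagents that add atoms: none
Why: Silyl triflate cleaves both tert-butyl groups (ester and vinylogous ester) by loss of tert-butyl cation under buffered, non-protic conditions that should spare the 1,1-disubstituted alkene, and the silyl ester and silyl ether hydrolyse on work-up.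

## Compound list

1 | 2-bromo-6-methylbenzaldehyde | Cc1cccc(Br)c1C=O | starting material
2 | (2-bromo-6-methylphenyl)methanol | Cc1cccc(Br)c1CO | intermediate
3 | 1-bromo-2-(bromomethyl)-3-methylbenzene | Cc1cccc(Br)c1CBr | intermediate
4 | 3-(2-bromo-6-methylphenyl)-N-methoxy-N-methylpropanamide | Cc1cccc(Br)c1CCC(=O)N(C)OC | intermediate
5 | 5-(2-bromo-6-methylphenyl)pent-1-en-3-one | Cc1cccc(Br)c1CCC(=O)C=C | intermediate
6 | tert-butyl{[(3Z)-5-(2-bromo-6-methylphenyl)penta-1,3-dien-3-yl]oxy}dimethylsilane | C=C/C(O[Si](C)(C)C(C)(C)C)=C/Cc1c(C)cccc1Br | intermediate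
7 | 5-chloropent-1-yne | C#CCCCCl | starting material
8 | [(1E)-5-chloro-2-methylpent-1-en-1-yl]dimethylalane | C[Al](C)/C=C(\C)CCCCl | intermediate
9 | (1E)-5-chloro-1-iodo-2-methylpent-1-ene | I/C=C(\C)CCCCl | intermediate
10 | [(1E)-5-chloro-2-methylpent-1-en-1-yl]lithium | [Li]/C=C(\C)CCCCl | intermediate
11 | tert-butyl (3E)-7-chloro-4-methyl-2-oxohept-3-enoate | CC(C)(C)OC(=O)C(=O)/C=C(\C)CCCCl | intermediate
12 | tert-butyl 2-[(1S,5S,6S)-5-[(2-bromo-6-methylphenyl)methyl]-4-[(tert-butyldimethylsilyl)oxy]-6-(3-chloropropyl)-6-methylcyclohex-3-en-1-yl]-2-oxoacetate | CC(C)(C)[Si](C)(C)OC1=CC[C@H](C(=O)C(=O)OC(C)(C)C)[C@@](C)(CCCCl)[C@@H]1Cc1c(C)cccc1Br | intermediate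
13 | tert-butyl 2-[(1S,2S,3S)-3-[(2-bromo-6-methylphenyl)methyl]-2-(3-chloropropyl)-2-methyl-4-oxocyclohexyl]-2-oxoacetate | O=C1CC[C@H](C(=O)C(=O)OC(C)(C)C)[C@@](C)(CCCCl)[C@@H]1Cc1c(C)cccc1Br | intermediate
14 | tert-butyl 2-[(1S,2S,3R)-3-[(2-bromo-6-methylphenyl)methyl]-2-(3-chloropropyl)-2-methyl-4-methylidenecyclohexyl]prop-2-enoate | C=C1CC[C@H](C(=C)C(=O)OC(C)(C)C)[C@@](C)(CCCCl)[C@@H]1Cc1c(C)cccc1Br | intermediate
15 | lithium enolate of the tert-butyl propanoate formed from 14 by hydride addition to the acrylate CH2 (ring substituents as in 14) | C=C1CC[C@H](C(C)=C(O[Li])OC(C)(C)C)[C@@](C)(CCCCl)[C@@H]1Cc1c(C)cccc1Br | intermediate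
16 | tert-butyl (1S,4aS,5R,8aS)-5-[(2-bromo-6-methylphenyl)methyl]-1,4a-dimethyl-6-methylidenedecahydronaphthalene-1-carboxylate | C=C1CC[C@H]2[C@@](C)(CCC[C@]2(C)C(=O)OC(C)(C)C)[C@@H]1Cc1c(C)cccc1Br | intermediate
17 | 3,4-di-tert-butoxycyclobut-3-ene-1,2-dione (di-tert-butyl squarate) | CC(C)(C)OC1=C(OC(C)(C)C)C(=O)C1=O | starting material
18 | lithium 2,3-di-tert-butoxy-1-methyl-4-oxocyclobut-2-en-1-olate | CC(C)(C)OC1=C(OC(C)(C)C)C(C)(O[Li])C1=O | intermediate
19 | 3-tert-butoxy-4-methylcyclobut-3-ene-1,2-dione | CC1=C(OC(C)(C)C)C(=O)C1=O | intermediate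
20 | aryllithium from 16 (lithium in place of bromine) | C=C1CC[C@H]2[C@@](C)(CCC[C@]2(C)C(=O)OC(C)(C)C)[C@@H]1Cc1c(C)cccc1[Li] | intermediate
21 | tert-butyl (1S,4aS,5R,8aS)-5-{[2-(2-tert-butoxy-1-hydroxy-3-methyl-4-oxocyclobut-2-en-1-yl)-6-methylphenyl]methyl}-1,4a-dimethyl-6-methylidenedecahydronaphthalene-1-carboxylate (carbinol epimers) | C=C1CC[C@H]2[C@@](C)(CCC[C@]2(C)C(=O)OC(C)(C)C)[C@@H]1Cc1c(C)cccc1C1(O)C(OC(C)(C)C)=C(C)C1=O | intermediate
22 | tert-butyl (1S,4aS,5R,8aS)-5-[(7-tert-butoxy-5,8-dihydroxy-2,6-dimethylnaphthalen-1-yl)methyl]-1,4a-dimethyl-6-methylidenedecahydronaphthalene-1-carboxylate | C=C1CC[C@H]2[C@@](C)(CCC[C@]2(C)C(=O)OC(C)(C)C)[C@@H]1Cc1c(C)ccc2c(O)c(C)c(OC(C)(C)C)c(O)c12 | intermediate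
23 | tert-butyl (1S,4aS,5R,8aS)-5-[(7-tert-butoxy-2,6-dimethyl-5,8-dioxo-5,8-dihydronaphthalen-1-yl)methyl]-1,4a-dimethyl-6-methylidenedecahydronaphthalene-1-carboxylate | C=C1CC[C@H]2[C@@](C)(CCC[C@]2(C)C(=O)OC(C)(C)C)[C@@H]1Cc1c(C)ccc2c1C(=O)C(OC(C)(C)C)=C(C)C2=O | intermediate
24 | trimethylsilyl (1S,4aS,5R,8aS)-5-{[2,6-dimethyl-5,8-dioxo-7-(trimethylsilyloxy)-5,8-dihydronaphthalen-1-yl]methyl}-1,4a-dimethyl-6-methylidenedecahydronaphthalene-1-carboxylate | C=C1CC[C@H]2[C@@](C)(CCC[C@]2(C)C(=O)O[Si](C)(C)C)[C@@H]1Cc1c(C)ccc2c1C(=O)C(O[Si](C)(C)C)=C(C)C2=O | intermediate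
25 | (1S,4aS,5R,8aS)-5-[(7-hydroxy-2,6-dimethyl-5,8-dioxo-5,8-dihydronaphthalen-1-yl)methyl]-1,4a-dimethyl-6-methylidenedecahydronaphthalene-1-carboxylic acid (CNP0259461.3) | C=C1CC[C@H]2[C@@](C)(CCC[C@]2(C)C(=O)O)[C@@H]1Cc1c(C)ccc2c1C(=O)C(O)=C(C)C2=O | target

## Step count and risk assessment

Total step count: 14. Longest linear sequence: 11 steps (steps 1–5, 8, 9, 10, 12, 13, 14).

Steps most likely to fail:

Step 8 (the proposed new method). The hindered β,β-disubstituted acceptor may turn over poorly on the chiral copper complex, or the ligand may discriminate the two faces of the chelate insufficiently. The fallback uses an achiral Lewis acid and a resolution. It sets out from 6 and 11: Sc(OTf)3 (10 mol %) in CH2Cl2 at −20 °C, followed by the same HF·pyridine treatment, should give racemic ketone, that is 13 together with its antipode ent-13 F1. Ketalisation of the ring ketone with (2R,3R)-butane-2,3-diol (pyridinium tosylate, benzene, reflux with water removal; the α-keto ester carbonyl should not ketalise) gives two diastereomeric dioxolanes, the ketal of 13 F2 and the ketal of ent-13 F3. These would be separated by chromatography or crystallisation, and hydrolysis of F2 (pyridinium tosylate, acetone/H2O, 50 °C) comes back to the route at 13.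

Step 10. The enolate may add to unreduced acrylate (oligomerisation), hydride may attack the ester carbonyl, or the chloride may be displaced too slowly. The fallback separates reduction from ring closure; it uses the same enolate, so it does not address a possible low C4 selectivity. It sets out from 14: conjugate reduction with [(Ph3P)CuH]6 (benzene, rt, aqueous work-up) gives the saturated ester F4 as a mixture of C4 epimers. Halide exchange (NaI, acetone, reflux) gives the iodide F5. Slow addition of F5 to LiN(i-Pr)2 in THF/DMPU at −78 → 0 °C under high dilution regenerates the same tetrasubstituted enolate and closes ring A, coming back to the route at 16.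

Step 13. The free hydroxyl of the vinylketene intermediate may attack the ketene (butenolide formation) faster than the 6π closure onto the ortho carbon, which is hindered by the neighbouring substituents, and the tert-butoxy group may be lost unevenly on heating. The fallback caps the carbinol. It sets out from 21: silylation (Me3SiCl, imidazole, DMF, 0 °C) gives the trimethylsilyl ether F6. Thermolysis (toluene, 110 °C) then gives the 4-silyloxy-1-naphthol F7, and oxidation with (NH4)2Ce(NO3)6 in MeCN/H2O at 0 °C comes back to the route at 23.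

Further compounds
F1 | step 8 | antipode of 13 (ent-13, formed with 13 as the racemate) | O=C1CC[C@@H](C(=O)C(=O)OC(C)(C)C)[C@](C)(CCCCl)[C@H]1Cc1c(C)cccc1Br
F2 | step 8 | (2R,3R)-butane-2,3-diyl ketal of 13 at the ring ketone | C[C@H]1OC2(CC[C@H](C(=O)C(=O)OC(C)(C)C)[C@@](C)(CCCCl)[C@@H]2Cc2c(C)cccc2Br)O[C@@H]1C
F3 | step 8 | (2R,3R)-butane-2,3-diyl ketal of ent-13 at the ring ketone | C[C@H]1OC2(CC[C@@H](C(=O)C(=O)OC(C)(C)C)[C@](C)(CCCCl)[C@H]2Cc2c(C)cccc2Br)O[C@@H]1C
F4 | step 10 | tert-butyl 2-substituted propanoate from 14 (acrylate C=C reduced, ring substituents as in 14, both C4 epimers) | C=C1CC[C@H](C(C)C(=O)OC(C)(C)C)[C@@](C)(CCCCl)[C@@H]1Cc1c(C)cccc1Br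
F5 | step 10 | iodide corresponding to F4 (3-iodopropyl in place of 3-chloropropyl) | C=C1CC[C@H](C(C)C(=O)OC(C)(C)C)[C@@](C)(CCCI)[C@@H]1Cc1c(C)cccc1Br
F6 | step 13 | trimethylsilyl ether of 21 at the carbinol oxygen | C=C1CC[C@H]2[C@@](C)(CCC[C@]2(C)C(=O)OC(C)(C)C)[C@@H]1Cc1c(C)cccc1C1(O[Si](C)(C)C)C(OC(C)(C)C)=C(C)C1=O
F7 | step 13 | mono-trimethylsilyl ether of hydroquinone 22 (silyloxy on the carbon peri to C11, free hydroxyl on the other) | C=C1CC[C@H]2[C@@](C)(CCC[C@]2(C)C(=O)OC(C)(C)C)[C@@H]1Cc1c(C)ccc2c(O)c(C)c(OC(C)(C)C)c(O[Si](C)(C)C)c12
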